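**Plan**

- Ring C of the flavone (O1, C2, C3, C4, C4a, C8a) is cut at three bonds at once: C4a–C4, C4–C3 and O1–C2. The carbonyl carbon C4 stands alone between the fully substituted ring A carbon C4a and a C2–C3 unit at the oxidation level of an alkyne, so C4 can be brought in as carbon monoxide.
- The pieces are 2-iodo-3,5,6-trimethoxyphenol (ring A, iodine at the future C4a, free hydroxyl at the future C8a), 1-ethynyl-2,3,4,5-tetramethoxybenzene (ring B with C2 and C3) and carbon monoxide.
- The iodophenol is made from 3,5-dimethoxyphenol by two carbamate-directed ortho-metalations (first oxygen for the C8 methoxy group, then iodine). The alkyne is made from 2,3,4-trimethoxybenzaldehyde by Dakin oxidation, methylation, iodination and Sonogashira coupling.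
- Forward order: rings A and B are carried in as finished arenes; ring C is the only ring formed, in the last step, which joins all three pieces.
- The target has no stereocentre. The issue is regiochemistry (5,7,8 versus 5,6,7 on ring A), which is fixed by the positions of iodine and the free hydroxyl in the iodophenol.

Key step: step 11

Remark: palladium-bound species of the catalytic cycles are transient catalyst forms and carry no compound number; the enaminone intermediate of the last step is drawn as its E isomer, and either geometry would close to the same flavone.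

**Route**

Step 1
Reactants: 1 3,5-dimethoxyphenol
Product: 2 3,5-dimethoxyphenyl N,N-diethylcarbamate
Conditions: ClCONEt2, K2CO3, MeCN, reflux
Reagents that add atoms: N,N-diethylcarbamoyl chloride, CCN(CC)C(Cl)=O
Why: O-carbamoylation of the phenoxide is a routine acyl substitution and installs the strongest oxygen-based directing group for ortho-metalation.

Step 2
Reactants: 2 3,5-dimethoxyphenyl N,N-diethylcarbamate
Product: 5 2-hydroxy-3,5-dimethoxyphenyl N,N-diethylcarbamate, via 2-lithio carbamate 3 (not isolated), via dimethyl arylboronate 4 (not isolated)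
Conditions: s-BuLi, TMEDA, THF, −78 °C; B(OMe)3, −78 °C to rt; AcOH, 30% H2O2, 0 °C to rt
Reagents that add atoms: hydrogen peroxide, OO; sec-butyllithium, CCC(C)[Li] (lithium of 3 only); trimethyl borate, COB(OC)OC (boron and two methoxy groups of 4 only)
Why: In this directed ortho-metalation the carbamate and the neighbouring methoxy group together should direct lithiation to the carbon between them at −78 °C, below the onset of the anionic ortho-Fries shift, and borylation followed by acidic peroxide oxidation turns the C–Li bond into C–OH without exposing the carbamate to a phenoxide.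

Step 3
Reactants: 5 2-hydroxy-3,5-dimethoxyphenyl N,N-diethylcarbamate
Product: 6 2,3,5-trimethoxyphenyl N,N-diethylcarbamate
Conditions: MeI, K2CO3, acetone, rt
Reagents that add atoms: iodomethane, CI
Why: Williamson O-methylation of the phenoxide at room temperature should be much faster than any shift of the tertiary carbamoyl group to the neighbouring oxygen, and the carbamate is inert to carbonate.

Step 4
Reactants: 6 2,3,5-trimethoxyphenyl N,N-diethylcarbamate
Product: 8 6-iodo-2,3,5-trimethoxyphenyl N,N-diethylcarbamate, via 6-lithio carbamate 7 (not isolated)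
Conditions: s-BuLi, TMEDA, THF, −78 °C; I2, THF, −78 °C to rt
Reagents that add atoms: iodine, II; sec-butyllithium, CCC(C)[Li] (lithium of 7 only)
Why: In this second directed ortho-metalation the one remaining position ortho to the carbamate is also flanked by a methoxy group, so it should be lithiated in preference to the position between the two methoxy groups, and iodine traps the aryllithium cold.

Step 5
Reactants: 8 6-iodo-2,3,5-trimethoxyphenyl N,N-diethylcarbamate
Product: 9 2-iodo-3,5,6-trimethoxyphenol
Conditions: NaOH, EtOH–H2O, reflux; then aq HCl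
Reagents that add atoms: none
Why: Alkaline hydrolysis of the aryl carbamate (addition–elimination at the carbamoyl carbon) frees the phenoxide, while the electron-rich aryl iodide and the methyl ethers have no reaction path with hydroxide, so prolonged heating of this hindered carbamate should be tolerated.

Step 6
Reactants: 10 2,3,4-trimethoxybenzaldehyde
Product: 12 2,3,4-trimethoxyphenol, via aryl formate 11 (not isolated)
Conditions: 30% H2O2, H2SO4 (cat.), MeOH, rt
Reagents that add atoms: hydrogen peroxide, OO
Why: In this Dakin oxidation the electron-rich aryl group, with methoxy groups ortho and para to the formyl carbon, migrates to oxygen in the peroxide adduct, and methanol cleaves the resulting formate in the same flask.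

Step 7
Reactants: 12 2,3,4-trimethoxyphenol
Product: 13 1,2,3,4-tetramethoxybenzene
Conditions: MeI, K2CO3, acetone, reflux
Reagents that add atoms: iodomethane, CI
Why: Williamson O-methylation of a simple phenol has no competing site.

Step 8
Reactants: 13 1,2,3,4-tetramethoxybenzene
Product: 14 1-iodo-2,3,4,5-tetramethoxybenzene
Conditions: NIS (1 equiv), CF3CO2H (cat.), MeCN, rt
Reagents that add atoms: N-iodosuccinimide, O=C1CCC(=O)N1I
Why: In this electrophilic aromatic iodination the two free positions of 13 are equivalent by symmetry, so only one mono-iodide can form, and one equivalent of reagent should hold the reaction at that stage.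

Step 9
Reactants: 14 1-iodo-2,3,4,5-tetramethoxybenzene; 15 trimethylsilylacetylene
Product: 16 trimethyl[(2,3,4,5-tetramethoxyphenyl)ethynyl]silane
Conditions: PdCl2(PPh3)2 (cat.), CuI (cat.), Et3N, THF, 50 °C
Reagents that add atoms: none
Why: Sonogashira coupling of an aryl iodide proceeds readily even on an electron-rich ring, and the silyl group blocks the second alkyne terminus against double coupling.

Step 10
Reactants: 16 trimethyl[(2,3,4,5-tetramethoxyphenyl)ethynyl]silane
Product: 17 1-ethynyl-2,3,4,5-tetramethoxybenzene
Conditions: K2CO3 (cat.), MeOH, rt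
Reagents that add atoms: none
Why: Methoxide-mediated protodesilylation cleaves the C(sp)–Si bond selectively and leaves the aryl ethers untouched.

Step 11
Reactants: 9 2-iodo-3,5,6-trimethoxyphenol; 17 1-ethynyl-2,3,4,5-tetramethoxybenzene; 18 carbon monoxide
Product: 21 5,7,8-trimethoxy-2-(2,3,4,5-tetramethoxyphenyl)-4H-chromen-4-one, via ortho-hydroxyaryl ynone 19 (not isolated), via enaminone 20 (not isolated)
Conditions: PdCl2(PPh3)2 (5 mol %), CO (20 bar), Et2NH, 120 °C
Reagents that add atoms: carbon monoxide 18, [C-]#[O+] (also listed as a reactant); diethylamine, CCNCC (held only in intermediate 20)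
Why: The divalent palladium precatalyst PdCl2(PPh3)2 is reduced in the amine to zerovalent palladium, which inserts into the C4a–I bond of 9; carbon monoxide then inserts to give a catalyst-bound aroyl species, and its coupling with alkyne 17 (amine as base, no copper) gives ynone 19. Diethylamine adds in conjugate fashion to 19 to give enaminone 20, and the phenol oxygen then attacks C2 and expels the amine (oxa-Michael addition–elimination), which closes ring C in the 6-endo-trig mode. The closest known reaction type is the carbonylative Sonogashira annulation of ortho-iodophenols with terminal alkynes to flavones in a secondary amine. No stereocentre is formed. Three selectivities are needed: carbonylative over direct coupling (which would lead on to a 2-arylbenzofuran), secured by carbon monoxide pressure, the absence of a copper co-catalyst and the ready acyl formation of an electron-rich aryl group; six-membered over five-membered (aurone, 5-exo-dig) closure, secured by routing the ynone through the enaminone, whose electrophilic carbon is C2; and the 5,7,8 pattern of ring A, secured because iodine marks C4a and the only free hydroxyl marks C8a in 9.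

**Compound list**

1 | 3,5-dimethoxyphenol | COc1cc(O)cc(OC)c1 | starting material
2 | 3,5-dimethoxyphenyl N,N-diethylcarbamate | CCN(CC)C(=O)Oc1cc(OC)cc(OC)c1 | intermediate
3 | 2-lithio-3,5-dimethoxyphenyl N,N-diethylcarbamate | CCN(CC)C(=O)Oc1cc(OC)cc(OC)c1[Li] | intermediate (not isolated)
4 | dimethyl [2-(diethylcarbamoyloxy)-4,6-dimethoxyphenyl]boronate | CCN(CC)C(=O)Oc1cc(OC)cc(OC)c1B(OC)OC | intermediate (not isolated)
5 | 2-hydroxy-3,5-dimethoxyphenyl N,N-diethylcarbamate | CCN(CC)C(=O)Oc1cc(OC)cc(OC)c1O | intermediate
6 | 2,3,5-trimethoxyphenyl N,N-diethylcarbamate | CCN(CC)C(=O)Oc1cc(OC)cc(OC)c1OC | intermediate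
7 | 6-lithio-2,3,5-trimethoxyphenyl N,N-diethylcarbamate | CCN(CC)C(=O)Oc1c([Li])c(OC)cc(OC)c1OC | intermediate (not isolated)
8 | 6-iodo-2,3,5-trimethoxyphenyl N,N-diethylcarbamate | CCN(CC)C(=O)Oc1c(I)c(OC)cc(OC)c1OC | intermediate
9 | 2-iodo-3,5,6-trimethoxyphenol | Oc1c(I)c(OC)cc(OC)c1OC | intermediate
10 | 2,3,4-trimethoxybenzaldehyde | COc1ccc(C=O)c(OC)c1OC | starting material
11 | 2,3,4-trimethoxyphenyl formate | COc1ccc(OC=O)c(OC)c1OC | intermediate (not isolated)
12 | 2,3,4-trimethoxyphenol | COc1ccc(O)c(OC)c1OC | intermediate
13 | 1,2,3,4-tetramethoxybenzene | COc1ccc(OC)c(OC)c1OC | intermediate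
14 | 1-iodo-2,3,4,5-tetramethoxybenzene | COc1cc(I)c(OC)c(OC)c1OC | intermediate
15 | trimethylsilylacetylene | C#C[Si](C)(C)C | starting material
16 | trimethyl[(2,3,4,5-tetramethoxyphenyl)ethynyl]silane | COc1cc(C#C[Si](C)(C)C)c(OC)c(OC)c1OC | intermediate
17 | 1-ethynyl-2,3,4,5-tetramethoxybenzene | C#Cc1cc(OC)c(OC)c(OC)c1OC | intermediate
18 | carbon monoxide | [C-]#[O+] | starting material
19 | 1-(2-hydroxy-3,4,6-trimethoxyphenyl)-3-(2,3,4,5-tetramethoxyphenyl)prop-2-yn-1-one | COc1cc(C#CC(=O)c2c(O)c(OC)c(OC)cc2OC)c(OC)c(OC)c1OC | intermediate (not isolated)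
20 | (E)-3-(diethylamino)-1-(2-hydroxy-3,4,6-trimethoxyphenyl)-3-(2,3,4,5-tetramethoxyphenyl)prop-2-en-1-one | CCN(CC)/C(=C/C(=O)c1c(O)c(OC)c(OC)cc1OC)c1cc(OC)c(OC)c(OC)c1OC | intermediate (not isolated)
21 | 5,7,8-trimethoxy-2-(2,3,4,5-tetramethoxyphenyl)-4H-chromen-4-one | COc1cc(-c2cc(=O)c3c(OC)cc(OC)c(OC)c3o2)c(OC)c(OC)c1OC | target

**Count**

Total step count: 11.
Longest linear sequence: 6 steps (steps 1–5 and 11; the alkyne branch, steps 6–10 and 11, is equally long).

**Steps most likely to fail**

Step 11. At a C–I bond flanked by two oxygen substituents, oxidative addition may be slow, coupling without uptake of carbon monoxide may outrun acyl formation and lead on to a benzofuran, or the ynone may close to the five-membered ring before the amine adds. The fallback sets out from 9 and 17, avoids palladium and carbon monoxide, takes C4 from DMF, and comes back to the route at 19. Phenol 9 is protected with MOMCl and i-Pr2NEt in CH2Cl2 as 2-iodo-1,4,5-trimethoxy-3-(methoxymethoxy)benzene F1. Iodine–lithium exchange with n-BuLi in THF at −78 °C gives [2-(methoxymethoxy)-3,4,6-trimethoxyphenyl]lithium F2, which is formylated with DMF to 2-(methoxymethoxy)-3,4,6-trimethoxybenzaldehyde F3. Alkyne 17 is deprotonated with n-BuLi in THF at −78 °C to [(2,3,4,5-tetramethoxyphenyl)ethynyl]lithium F4, which adds to F3 to give the racemic propargylic alcohol F5. MnO2 in CH2Cl2 should oxidise F5 to the protected ynone F6, and HCl in MeOH removes the acetal to give ynone 19. Diethylamine in ethanol then takes 19 through enaminone 20 to 21, as in the closing phase of step 11.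

Step 5. Hydrolysis of a carbamate flanked by iodine and a methoxy group may be very slow, and forcing it may cost the iodine. The fallback sets out from 6, removes the carbamate before iodine is present and re-installs a directing group that leaves under mild conditions, and comes back at 9. LiAlH4 in refluxing THF should cleave 6 to 2,3,5-trimethoxyphenol F7. SEMCl and i-Pr2NEt in CH2Cl2 give trimethyl[2-[(2,3,5-trimethoxyphenoxy)methoxy]ethyl]silane F8. Directed ortho-metalation with n-BuLi and TMEDA in Et2O at 0 °C, at the position between the acetal oxygen and a methoxy group, gives [3,4,6-trimethoxy-2-[[2-(trimethylsilyl)ethoxy]methoxy]phenyl]lithium F9, and iodine converts it into [2-[(2-iodo-3,5,6-trimethoxyphenoxy)methoxy]ethyl]trimethylsilane F10. Bu4NF in warm THF then removes the acetal to give 9.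

Step 2. Deprotonation may occur between the two methoxy groups instead of next to the carbamate, or the carbamoyl group may shift to carbon (anionic ortho-Fries) before the borate quench. The fallback sets out from 1, introduces the oxygen by formylation and Baeyer–Villiger oxidation instead of metalation, and comes back at 5. Magnesium-mediated ortho-formylation of 1 (MgCl2, Et3N, paraformaldehyde, MeCN, reflux) gives 2-hydroxy-4,6-dimethoxybenzaldehyde F11. Carbamoylation (ClCONEt2, K2CO3, MeCN, reflux) gives 2-formyl-3,5-dimethoxyphenyl N,N-diethylcarbamate F12. Baeyer–Villiger oxidation with mCPBA in CH2Cl2 gives 2-(formyloxy)-3,5-dimethoxyphenyl N,N-diethylcarbamate F13, and acid-catalysed methanolysis (MeOH, cat. HCl, rt) of the formate gives 5.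

**Further compounds**

F1 | step 11 | 2-iodo-1,4,5-trimethoxy-3-(methoxymethoxy)benzene | COCOc1c(I)c(OC)cc(OC)c1OC
F2 | step 11 | [2-(methoxymethoxy)-3,4,6-trimethoxyphenyl]lithium | COCOc1c([Li])c(OC)cc(OC)c1OC
F3 | step 11 | 2-(methoxymethoxy)-3,4,6-trimethoxybenzaldehyde | COCOc1c(C=O)c(OC)cc(OC)c1OC
F4 | step 11 | [(2,3,4,5-tetramethoxyphenyl)ethynyl]lithium | [Li]C#Cc1cc(OC)c(OC)c(OC)c1OC
F5 | step 11 | rac-1-[2-(methoxymethoxy)-3,4,6-trimethoxyphenyl]-3-(2,3,4,5-tetramethoxyphenyl)prop-2-yn-1-ol | COCOc1c(C(O)C#Cc2cc(OC)c(OC)c(OC)c2OC)c(OC)cc(OC)c1OC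
F6 | step 11 | 1-[2-(methoxymethoxy)-3,4,6-trimethoxyphenyl]-3-(2,3,4,5-tetramethoxyphenyl)prop-2-yn-1-one | COCOc1c(C(=O)C#Cc2cc(OC)c(OC)c(OC)c2OC)c(OC)cc(OC)c1OC
F7 | step 5 | 2,3,5-trimethoxyphenol | COc1cc(O)c(OC)c(OC)c1
F8 | step 5 | trimethyl[2-[(2,3,5-trimethoxyphenoxy)methoxy]ethyl]silane | COc1cc(OCOCC[Si](C)(C)C)c(OC)c(OC)c1
F9 | step 5 | [3,4,6-trimethoxy-2-[[2-(trimethylsilyl)ethoxy]methoxy]phenyl]lithium | COc1cc(OC)c([Li])c(OCOCC[Si](C)(C)C)c1OC
F10 | step 5 | [2-[(2-iodo-3,5,6-trimethoxyphenoxy)methoxy]ethyl]trimethylsilane | COc1cc(OC)c(I)c(OCOCC[Si](C)(C)C)c1OC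
F11 | step 2 | 2-hydroxy-4,6-dimethoxybenzaldehyde | COc1cc(O)c(C=O)c(OC)c1
F12 | step 2 | 2-formyl-3,5-dimethoxyphenyl N,N-diethylcarbamate | CCN(CC)C(=O)Oc1cc(OC)cc(OC)c1C=O
F13 | step 2 | 2-(formyloxy)-3,5-dimethoxyphenyl N,N-diethylcarbamate | CCN(CC)C(=O)Oc1cc(OC)cc(OC)c1OC=O
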